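**Plan**

Numbering: quinone ring C1–C6 with C1=O lying between methyl-bearing C2 and chain-bearing C6, C4=O para to it, C3 and C5 unsubstituted; chain C1'–C16' counted from the ring.
Enabling feature: in this 2-methyl-6-alkyl-1,4-benzoquinone ring, C1 can come from carbon monoxide, C2–C4 from a propenyl(methoxy)carbene and C5–C6 from a terminal alkyne on C1'.
Retrosynthesis: remove the two silyl groups and the quinone oxidation level, then cut ring bonds C4–C5, C6–C1 and C1–C2 (benzannulation), then C1'–C(sp) (ethynylation), C9'–C10' (B-alkyl Suzuki) and C11'–C12' (iodo-aldol).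
Forward: the C10'–C16' head iodide is made from 4-methylpent-3-enal and ethyl propiolate, the C1'–C9' triene from geraniol; they are joined at C9'–C10', the ethynyl group is placed on C1', and the ring is built last on the finished chain.
Stereochemistry: C12' (R) comes from the catalyst-controlled iodo-aldol; 10'E from the Z-iodoacrylate geometry, kept through the Suzuki coupling; 2'E and 6'E from geraniol and the E-selective allylic oxidation.

Key step: step 13

Assumption: the (S)-diphenylprolinol-derived oxazaborolidinium catalyst is taken to leave the Si face of aldehyde 2 open, which gives 12'R; the sense would be checked on 6 by MTPA ester analysis and the enantiomeric catalyst used if it is the opposite.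

**Route**

Step 1
Reactants: 1 4-methylpent-3-en-1-ol
Product: 2 4-methylpent-3-enal
Conditions: Dess–Martin periodinane, NaHCO3, CH2Cl2, 0 °C→rt; used at once as a cold solution
Reagents that add atoms: none
Why: Dess–Martin oxidation of the primary alcohol under bicarbonate buffering is fast and essentially neutral, so the β,γ-unsaturated aldehyde should form without migration of the double bond into conjugation.

Step 2
Reactants: 2 4-methylpent-3-enal; 3 ethyl propiolate
Product: 6 ethyl (2Z)-2-[(1R)-1-hydroxy-4-methylpent-3-en-1-yl]-3-iodoprop-2-enoate, via silyl allenoate 4 (not isolated), via trimethylsilyl ether 5 (not isolated)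
Conditions: TMSI, (S)-o-tolyl-oxazaborolidinium triflimide (20 mol %), CH2Cl2, −78 °C; then 1 M HCl, THF, 0 °C
Reagents that add atoms: iodotrimethylsilane, C[Si](C)(C)I
Why: In this catalytic asymmetric three-component iodo-aldol (β-iodo Morita–Baylis–Hillman type) reaction, iodide from TMSI adds to 3 to give allenoate 4, whose central carbon adds in a Mukaiyama-type aldol to catalyst-bound 2 on the side away from iodine (hence Z) and on the Si face left open by the catalyst (hence 12'R), and silyl ether 5 is cleaved on acidic work-up.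

Step 3
Reactants: 6 ethyl (2Z)-2-[(1R)-1-hydroxy-4-methylpent-3-en-1-yl]-3-iodoprop-2-enoate
Product: 7 (2E,3R)-2-(iodomethylidene)-6-methylhept-5-ene-1,3-diol
Conditions: DIBAL-H (3.5 equiv), CH2Cl2, −78 °C; aq. Rochelle salt
Reagents that add atoms: none
Why: DIBAL-H 1,2-reduction of the enoate to the allylic alcohol should leave the vinyl iodide, the trisubstituted alkene and the carbinol centre untouched at −78 °C (the iodoalkene descriptor changes from Z to E only because the priorities change).

Step 4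
Reactants: 7 (2E,3R)-2-(iodomethylidene)-6-methylhept-5-ene-1,3-diol
Product: 8 (2E,3R)-1,3-bis[(tert-butyldimethylsilyl)oxy]-2-(iodomethylidene)-6-methylhept-5-ene
Conditions: TBSOTf, 2,6-lutidine, CH2Cl2, −78→0 °C
Reagents that add atoms: tert-butyldimethylsilyl trifluoromethanesulfonate, CC(C)(C)[Si](C)(C)OS(=O)(=O)C(F)(F)F
Why: Silylation of a primary and a secondary allylic alcohol with the silyl triflate and a hindered pyridine base is fast at low temperature and does not affect the vinyl iodide or the stereocentre.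

Step 5
Reactants: 9 geraniol
Product: 10 1-({[(2E)-3,7-dimethylocta-2,6-dien-1-yl]oxy}methyl)-4-methoxybenzene
Conditions: NaH, THF/DMF, 0 °C; PMBCl, Bu4NI (cat.), rt
Reagents that add atoms: 4-methoxybenzyl chloride, COc1ccc(CCl)cc1
Why: Williamson etherification gives an ether that tolerates the oxidation, ylide, borane and palladium steps and can later be removed oxidatively without touching silyl ethers.

Step 6
Reactants: 10 1-({[(2E)-3,7-dimethylocta-2,6-dien-1-yl]oxy}methyl)-4-methoxybenzene
Product: 12 (2E,6E)-8-[(4-methoxybenzyl)oxy]-2,6-dimethylocta-2,6-dienal, via allylic alcohol 11 (not isolated)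
Conditions: SeO2 (cat.), t-BuOOH, salicylic acid (cat.), CH2Cl2, 0 °C→rt; then MnO2, CH2Cl2, rt
Reagents that add atoms: tert-butyl hydroperoxide, CC(C)(C)OO
Why: Selenium dioxide-catalysed allylic oxidation (ene reaction, then [2,3]-sigmatropic shift) attacks the E-methyl of the more electron-rich terminal alkene, the 2,3-alkene being deactivated by the allylic ether oxygen, and manganese dioxide takes alcohol 11 in the crude mixture on to the (E)-enal.

Step 7
Reactants: 12 (2E,6E)-8-[(4-methoxybenzyl)oxy]-2,6-dimethylocta-2,6-dienal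
Product: 13 1-({[(2E,6E)-3,7-dimethylnona-2,6,8-trien-1-yl]oxy}methyl)-4-methoxybenzene
Conditions: Ph3PCH3Br, KOtBu, THF, 0 °C→rt
Reagents that add atoms: methyltriphenylphosphonium bromide, C[P+](c1ccccc1)(c1ccccc1)c1ccccc1.[Br-]
Why: Wittig methylenation of the α-methyl enal with the non-stabilised ylide should give the terminal 1,3-diene without disturbing the 6E geometry.

Step 8
Reactants: 13 1-({[(2E,6E)-3,7-dimethylnona-2,6,8-trien-1-yl]oxy}methyl)-4-methoxybenzene; 8 (2E,3R)-1,3-bis[(tert-butyldimethylsilyl)oxy]-2-(iodomethylidene)-6-methylhept-5-ene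
Product: 15 1-({[(2E,6E,10E,12R)-12-[(tert-butyldimethylsilyl)oxy]-11-{[(tert-butyldimethylsilyl)oxy]methyl}-3,7,15-trimethylhexadeca-2,6,10,14-tetraen-1-yl]oxy}methyl)-4-methoxybenzene, via B-alkyl-9-BBN borane 14 (not isolated)
Conditions: 9-BBN, THF, 0 °C→rt; then 8, PdCl2(dppf) (cat.), AsPh3 (cat.), Cs2CO3, DMF/H2O, rt
Reagents that add atoms: none
Why: In this B-alkyl Suzuki–Miyaura coupling 9-BBN adds only to the monosubstituted terminal alkene of 13 with boron on C9', and borane 14 couples with iodide 8 with retention of alkene geometry, which fixes 10'E with the silyloxymethyl group cis to C9'.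

Step 9
Reactants: 15 1-({[(2E,6E,10E,12R)-12-[(tert-butyldimethylsilyl)oxy]-11-{[(tert-butyldimethylsilyl)oxy]methyl}-3,7,15-trimethylhexadeca-2,6,10,14-tetraen-1-yl]oxy}methyl)-4-methoxybenzene
Product: 16 (2E,6E,10E,12R)-12-[(tert-butyldimethylsilyl)oxy]-11-{[(tert-butyldimethylsilyl)oxy]methyl}-3,7,15-trimethylhexadeca-2,6,10,14-tetraen-1-ol
Conditions: DDQ, CH2Cl2/pH 7 buffer, 0 °C
Reagents that add atoms: none
Why: Oxidative cleavage of the 4-methoxybenzyl ether by DDQ (benzylic hydride abstraction, then hydrolysis) under buffered biphasic conditions is selective for the electron-rich benzyl ether over silyl ethers and isolated alkenes.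

Step 10
Reactants: 16 (2E,6E,10E,12R)-12-[(tert-butyldimethylsilyl)oxy]-11-{[(tert-butyldimethylsilyl)oxy]methyl}-3,7,15-trimethylhexadeca-2,6,10,14-tetraen-1-ol
Product: 18 (2E,6E,10E,12R)-1-bromo-12-[(tert-butyldimethylsilyl)oxy]-11-{[(tert-butyldimethylsilyl)oxy]methyl}-3,7,15-trimethylhexadeca-2,6,10,14-tetraene, via allylic mesylate 17 (not isolated)
Conditions: MsCl, Et3N, THF, −40 °C; then LiBr, THF, −40→0 °C
Reagents that add atoms: lithium bromide, [Li+].[Br-]
Why: Mesylation followed by SN2 displacement with bromide at low temperature converts the primary allylic alcohol into the bromide under non-acidic conditions, without allylic transposition or loss of the 2'E geometry.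

Step 11
Reactants: 18 (2E,6E,10E,12R)-1-bromo-12-[(tert-butyldimethylsilyl)oxy]-11-{[(tert-butyldimethylsilyl)oxy]methyl}-3,7,15-trimethylhexadeca-2,6,10,14-tetraene
Product: 19 (4E,8E,12E,14R)-14-[(tert-butyldimethylsilyl)oxy]-13-{[(tert-butyldimethylsilyl)oxy]methyl}-5,9,17-trimethyloctadeca-4,8,12,16-tetraen-1-yne
Conditions: HC≡CMgBr (excess), CuCl (cat.), THF, 0 °C→rt
Reagents that add atoms: ethynylmagnesium bromide, C#C[Mg]Br
Why: Copper-catalysed substitution of a primary allylic bromide by an alkynyl Grignard reagent occurs at the unhindered α-carbon and gives the skipped (1,4-) enyne, an excess of the acetylide suppressing dialkylation.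

Step 12
Reactants: 20 (E)-1-bromoprop-1-ene; 21 chromium hexacarbonyl
Product: 24 pentacarbonyl[(2E)-1-methoxybut-2-en-1-ylidene]chromium, via propenyllithium 22 (not isolated), via lithium acylchromate 23 (not isolated)
Conditions: t-BuLi (2 equiv), Et2O, −78 °C; Cr(CO)6, Et2O, −78 °C→rt; then Me3OBF4, CH2Cl2, 0 °C
Reagents that add atoms: trimethyloxonium tetrafluoroborate, C[O+](C)C.F[B-](F)(F)F
Why: In this Fischer carbene synthesis bromine–lithium exchange with retention of geometry gives 22, which adds to a CO ligand of 21 to form acylchromate 23, and O-methylation with the oxonium salt gives the alkenyl(methoxy)carbene complex.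

Step 13
Reactants: 19 (4E,8E,12E,14R)-14-[(tert-butyldimethylsilyl)oxy]-13-{[(tert-butyldimethylsilyl)oxy]methyl}-5,9,17-trimethyloctadeca-4,8,12,16-tetraen-1-yne; 24 pentacarbonyl[(2E)-1-methoxybut-2-en-1-ylidene]chromium
Product: 26 2-[(2E,6E,10E,12R)-12-[(tert-butyldimethylsilyl)oxy]-11-{[(tert-butyldimethylsilyl)oxy]methyl}-3,7,15-trimethylhexadeca-2,6,10,14-tetraen-1-yl]-4-methoxy-6-methylphenol, via tricarbonylchromium arene complex 25 (not isolated)
Conditions: 24 (1.5 equiv), degassed THF (0.05 M), 50 °C, Ar; then air, Et2O, rt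
Reagents that add atoms: none
Why: Dötz benzannulation: loss of one CO from 24 lets the alkyne of 19 coordinate and insert into the Cr=C bond with its CH terminus bonded to the methoxy carbon (C4–C5); CO insertion then gives a chromium-bound dienylketene (C6–C1), and 6π-electrocyclisation onto the propenyl β-carbon (C1–C2) followed by enolisation gives the arene, first as complex 25 and after air oxidation as phenol 26. The closest known reaction type is the benzannulation of alkenyl(alkoxy)carbene chromium complexes with terminal alkynes and with 1,4-enynes in prenylquinone synthesis. The one ring is closed as a six-membered carbocycle by 6π-electrocyclic closure of the dienylketene. No stereocentre is formed, and C12', the four chain alkenes and both silyl ethers are spectators. The step needs regiocontrol of the alkyne insertion, which the size difference between the alkyne hydrogen and the C1' methylene secures by placing the chain on C6 next to the CO-derived C1 and leaving the propenyl methyl on C2; the trisubstituted alkenes are inert to the carbene at 50 °C, and dilution suppresses uptake of a second alkyne.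

Step 14
Reactants: 26 2-[(2E,6E,10E,12R)-12-[(tert-butyldimethylsilyl)oxy]-11-{[(tert-butyldimethylsilyl)oxy]methyl}-3,7,15-trimethylhexadeca-2,6,10,14-tetraen-1-yl]-4-methoxy-6-methylphenol
Product: 27 2-[(2E,6E,10E,12R)-12-[(tert-butyldimethylsilyl)oxy]-11-{[(tert-butyldimethylsilyl)oxy]methyl}-3,7,15-trimethylhexadeca-2,6,10,14-tetraen-1-yl]-6-methylcyclohexa-2,5-diene-1,4-dione
Conditions: PhI(OAc)2, MeCN/H2O, 0 °C
Reagents that add atoms: water, O
Why: Hypervalent-iodine oxidative demethylation of a 4-methoxyphenol (ligand exchange at iodine(III), attack of water at C4, loss of methanol from the hemiketal) gives the 1,4-benzoquinone under conditions that should leave trisubstituted alkenes and silyl ethers intact.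

Step 15
Reactants: 27 2-[(2E,6E,10E,12R)-12-[(tert-butyldimethylsilyl)oxy]-11-{[(tert-butyldimethylsilyl)oxy]methyl}-3,7,15-trimethylhexadeca-2,6,10,14-tetraen-1-yl]-6-methylcyclohexa-2,5-diene-1,4-dione
Product: 28 2-[(2E,6E,10E,12R)-12-hydroxy-11-(hydroxymethyl)-3,7,15-trimethylhexadeca-2,6,10,14-tetraen-1-yl]-6-methylcyclohexa-2,5-diene-1,4-dione
Conditions: 48% aq. HF, MeCN, 0 °C
Reagents that add atoms: none
Why: Acidic fluoride cleaves both Si–O bonds while avoiding the basic media in which 2-allyl quinones isomerise to chromenols, and the allylic carbinol centre C12' should not ionise at 0 °C.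

**Compound list**

1 | 4-methylpent-3-en-1-ol | CC(C)=CCCO | starting material
2 | 4-methylpent-3-enal | CC(C)=CCC=O | intermediate
3 | ethyl propiolate | C#CC(=O)OCC | starting material
4 | [(1-ethoxy-3-iodopropa-1,2-dien-1-yl)oxy]trimethylsilane | CCOC(O[Si](C)(C)C)=C=CI | intermediate
5 | ethyl (2Z)-3-iodo-2-[(1R)-4-methyl-1-[(trimethylsilyl)oxy]pent-3-en-1-yl]prop-2-enoate | CC(C)=CC[C@@H](O[Si](C)(C)C)/C(=C/I)C(=O)OCC | intermediate
6 | ethyl (2Z)-2-[(1R)-1-hydroxy-4-methylpent-3-en-1-yl]-3-iodoprop-2-enoate | CC(C)=CC[C@@H](O)/C(=C/I)C(=O)OCC | intermediate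
7 | (2E,3R)-2-(iodomethylidene)-6-methylhept-5-ene-1,3-diol | CC(C)=CC[C@@H](O)/C(=C/I)CO | intermediate
8 | (2E,3R)-1,3-bis[(tert-butyldimethylsilyl)oxy]-2-(iodomethylidene)-6-methylhept-5-ene | CC(C)=CC[C@@H](O[Si](C)(C)C(C)(C)C)/C(=C/I)CO[Si](C)(C)C(C)(C)C | intermediate
9 | geraniol, (2E)-3,7-dimethylocta-2,6-dien-1-ol | CC(C)=CCC/C(C)=C/CO | starting material
10 | 1-({[(2E)-3,7-dimethylocta-2,6-dien-1-yl]oxy}methyl)-4-methoxybenzene | CC(C)=CCC/C(C)=C/COCc1ccc(OC)cc1 | intermediate
11 | (2E,6E)-8-[(4-methoxybenzyl)oxy]-2,6-dimethylocta-2,6-dien-1-ol | OC/C(C)=C/CC/C(C)=C/COCc1ccc(OC)cc1 | intermediate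
12 | (2E,6E)-8-[(4-methoxybenzyl)oxy]-2,6-dimethylocta-2,6-dienal | O=C/C(C)=C/CC/C(C)=C/COCc1ccc(OC)cc1 | intermediate
13 | 1-({[(2E,6E)-3,7-dimethylnona-2,6,8-trien-1-yl]oxy}methyl)-4-methoxybenzene | C=C/C(C)=C/CC/C(C)=C/COCc1ccc(OC)cc1 | intermediate
14 | 9-[(3E,7E)-9-[(4-methoxybenzyl)oxy]-3,7-dimethylnona-3,7-dien-1-yl]-9-borabicyclo[3.3.1]nonane | B1(C2CCCC1CCC2)CC/C(C)=C/CC/C(C)=C/COCc1ccc(OC)cc1 | intermediate
15 | 1-({[(2E,6E,10E,12R)-12-[(tert-butyldimethylsilyl)oxy]-11-{[(tert-butyldimethylsilyl)oxy]methyl}-3,7,15-trimethylhexadeca-2,6,10,14-tetraen-1-yl]oxy}methyl)-4-methoxybenzene | CC(C)=CC[C@@H](O[Si](C)(C)C(C)(C)C)/C(=C/CC/C(C)=C/CC/C(C)=C/COCc1ccc(OC)cc1)CO[Si](C)(C)C(C)(C)C | intermediate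
16 | (2E,6E,10E,12R)-12-[(tert-butyldimethylsilyl)oxy]-11-{[(tert-butyldimethylsilyl)oxy]methyl}-3,7,15-trimethylhexadeca-2,6,10,14-tetraen-1-ol | CC(C)=CC[C@@H](O[Si](C)(C)C(C)(C)C)/C(=C/CC/C(C)=C/CC/C(C)=C/CO)CO[Si](C)(C)C(C)(C)C | intermediate
17 | (2E,6E,10E,12R)-12-[(tert-butyldimethylsilyl)oxy]-11-{[(tert-butyldimethylsilyl)oxy]methyl}-3,7,15-trimethylhexadeca-2,6,10,14-tetraen-1-yl methanesulfonate | CC(C)=CC[C@@H](O[Si](C)(C)C(C)(C)C)/C(=C/CC/C(C)=C/CC/C(C)=C/COS(C)(=O)=O)CO[Si](C)(C)C(C)(C)C | intermediate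
18 | (2E,6E,10E,12R)-1-bromo-12-[(tert-butyldimethylsilyl)oxy]-11-{[(tert-butyldimethylsilyl)oxy]methyl}-3,7,15-trimethylhexadeca-2,6,10,14-tetraene | CC(C)=CC[C@@H](O[Si](C)(C)C(C)(C)C)/C(=C/CC/C(C)=C/CC/C(C)=C/CBr)CO[Si](C)(C)C(C)(C)C | intermediate
19 | (4E,8E,12E,14R)-14-[(tert-butyldimethylsilyl)oxy]-13-{[(tert-butyldimethylsilyl)oxy]methyl}-5,9,17-trimethyloctadeca-4,8,12,16-tetraen-1-yne | CC(C)=CC[C@@H](O[Si](C)(C)C(C)(C)C)/C(=C/CC/C(C)=C/CC/C(C)=C/CC#C)CO[Si](C)(C)C(C)(C)C | intermediate
20 | (E)-1-bromoprop-1-ene | C/C=C/Br | starting material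
21 | chromium hexacarbonyl | O=C=[Cr](=C=O)(=C=O)(=C=O)(=C=O)=C=O | starting material
22 | (E)-prop-1-en-1-yllithium | C/C=C/[Li] | intermediate
23 | lithium pentacarbonyl[(2E)-1-oxidobut-2-en-1-ylidene]chromate | C/C=C/C([O-])=[Cr](=C=O)(=C=O)(=C=O)(=C=O)=C=O.[Li+] | intermediate
24 | pentacarbonyl[(2E)-1-methoxybut-2-en-1-ylidene]chromium | C/C=C/C(OC)=[Cr](=C=O)(=C=O)(=C=O)(=C=O)=C=O | intermediate
25 | tricarbonyl(η6-arene)chromium complex of phenol 26 (SMILES written as arene plus Cr(CO)3 fragment) | CC(C)=CC[C@@H](O[Si](C)(C)C(C)(C)C)/C(=C/CC/C(C)=C/CC/C(C)=C/Cc1cc(OC)cc(C)c1O)CO[Si](C)(C)C(C)(C)C.O=C=[Cr](=C=O)=C=O | intermediate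
26 | 2-[(2E,6E,10E,12R)-12-[(tert-butyldimethylsilyl)oxy]-11-{[(tert-butyldimethylsilyl)oxy]methyl}-3,7,15-trimethylhexadeca-2,6,10,14-tetraen-1-yl]-4-methoxy-6-methylphenol | CC(C)=CC[C@@H](O[Si](C)(C)C(C)(C)C)/C(=C/CC/C(C)=C/CC/C(C)=C/Cc1cc(OC)cc(C)c1O)CO[Si](C)(C)C(C)(C)C | intermediate
27 | 2-[(2E,6E,10E,12R)-12-[(tert-butyldimethylsilyl)oxy]-11-{[(tert-butyldimethylsilyl)oxy]methyl}-3,7,15-trimethylhexadeca-2,6,10,14-tetraen-1-yl]-6-methylcyclohexa-2,5-diene-1,4-dione | CC(C)=CC[C@@H](O[Si](C)(C)C(C)(C)C)/C(=C/CC/C(C)=C/CC/C(C)=C/CC1=CC(=O)C=C(C)C1=O)CO[Si](C)(C)C(C)(C)C | intermediate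
28 | 2-[(2E,6E,10E,12R)-12-hydroxy-11-(hydroxymethyl)-3,7,15-trimethylhexadeca-2,6,10,14-tetraen-1-yl]-6-methylcyclohexa-2,5-diene-1,4-dione (CNP0201434.1) | CC(C)=CC[C@@H](O)/C(=C/CC/C(C)=C/CC/C(C)=C/CC1=CC(=O)C=C(C)C1=O)CO | target

**Count and risks**

Total step count: 15. Longest linear sequence: 11 steps (1, 2, 3, 4, 8, 9, 10, 11, 13, 14, 15, from 4-methylpent-3-en-1-ol).

Steps most likely to fail:

Step 2. The oxazaborolidinium ion may discriminate poorly between the faces of an unbranched aliphatic aldehyde, and the β,γ-double bond of 2 may drift into conjugation before the C–C bond forms. Fallback: the stereocentre is obtained by resolution instead of asymmetric catalysis. Setting out from 2 and 3, magnesium iodide in CH2Cl2 at 0 °C would give the racemic (Z)-iodo ester F1. A Pseudomonas cepacia lipase with vinyl acetate in tert-butyl methyl ether is expected, by the usual size model for secondary alcohols (substituted acrylate as large group, CH2 chain as medium group), to acylate the (R)-alcohol, giving the (R)-acetate F2. F2 is separated from the unreacted (S)-alcohol and reduced with excess DIBAL-H (CH2Cl2, −78 °C) to diol 7, where the route is rejoined.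

Step 13. The alkyne may insert with imperfect regiocontrol, or the skipped enyne may isomerise or be diverted at chromium to non-phenolic products. Fallback: the ring is brought in preformed as an aryl nucleophile. The sequence sets out from bromide 18 and bypasses steps 11 to 14. Commercial 4-methoxy-2-methylphenol is brominated ortho to the hydroxyl (Br2, CH2Cl2, 0 °C) to 2-bromo-4-methoxy-6-methylphenol F3 and O-methylated (MeI, K2CO3, acetone) to 1-bromo-2,5-dimethoxy-3-methylbenzene F4. Magnesium in THF converts F4 into (2,5-dimethoxy-3-methylphenyl)magnesium bromide F5, which is alkylated by 18 at the primary allylic carbon under CuBr·SMe2 catalysis at −20 °C to give the dimethoxyarene F6. Ceric ammonium nitrate (MeCN/H2O, 0 °C) then oxidises F6 to quinone 27, where the route is rejoined.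

Step 11. The acetylide may attack the tertiary γ-carbon (SN2′), acetylene may be alkylated twice, or the basic Grignard medium may move the skipped enyne into conjugation. Fallback: a silyl-capped acetylene is coupled as its copper acetylide under carbonate base and unmasked afterwards. Setting out from 18, (trimethylsilyl)acetylene, CuI, K2CO3 and NaI in DMF at rt would give the silyl enyne F7, and K2CO3 in MeOH at 0 °C removes the silyl group to give 19, where the route is rejoined.

**Further compounds**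

F1 | step 2 | ethyl (2Z)-2-(1-hydroxy-4-methylpent-3-en-1-yl)-3-iodoprop-2-enoate, racemate | CC(C)=CCC(O)/C(=C/I)C(=O)OCC
F2 | step 2 | ethyl (2Z)-2-[(1R)-1-acetoxy-4-methylpent-3-en-1-yl]-3-iodoprop-2-enoate | CC(C)=CC[C@@H](OC(C)=O)/C(=C/I)C(=O)OCC
F3 | step 13 | 2-bromo-4-methoxy-6-methylphenol | Cc1cc(OC)cc(Br)c1O
F4 | step 13 | 1-bromo-2,5-dimethoxy-3-methylbenzene | COc1cc(C)c(OC)c(Br)c1
F5 | step 13 | (2,5-dimethoxy-3-methylphenyl)magnesium bromide | COc1cc(C)c(OC)c([Mg]Br)c1
F6 | step 13 | 1-[(2E,6E,10E,12R)-12-[(tert-butyldimethylsilyl)oxy]-11-{[(tert-butyldimethylsilyl)oxy]methyl}-3,7,15-trimethylhexadeca-2,6,10,14-tetraen-1-yl]-2,5-dimethoxy-3-methylbenzene | CC(C)=CC[C@@H](O[Si](C)(C)C(C)(C)C)/C(=C/CC/C(C)=C/CC/C(C)=C/Cc1cc(OC)cc(C)c1OC)CO[Si](C)(C)C(C)(C)C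
F7 | step 11 | (4E,8E,12E,14R)-14-[(tert-butyldimethylsilyl)oxy]-13-{[(tert-butyldimethylsilyl)oxy]methyl}-5,9,17-trimethyl-1-(trimethylsilyl)octadeca-4,8,12,16-tetraen-1-yne | CC(C)=CC[C@@H](O[Si](C)(C)C(C)(C)C)/C(=C/CC/C(C)=C/CC/C(C)=C/CC#C[Si](C)(C)C)CO[Si](C)(C)C(C)(C)C
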